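Solid electrophile cannot react while it is solid, and these two flasks differ in the nucleophile charge.

- dusk: solid electrophile 20 mM; nucleophile 2.60 equiv; time 10 min
- dawn: solid electrophile 20 mM; nucleophile 2.00 equiv; time 10 min

    electrophile + nucleophile → acid set free + target (k1 = 0.40 /M/s)
    nucleophile + acid set free ⇌ protonated nucleophile, settled at all times (K2 = 1.6 × 10⁵ /M)
    solid electrophile ⇌ electrophile, rate k3*(cs3 - [electrophile]) while solid is left; crystals form when [electrophile] > cs3 (cs3 = 2.8 mM, k3 = 0.022 /s)
    nucleophile + target → over-reaction product (k4 = 0.87 /M/s)

* part of the solid electrophile that has reacted (what has only dissolved counts as not reacted) at the end, dusk
* part of the solid electrophile that has reacted (what has only dissolved counts as not reacted) at the end, dawn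
* what raising the equivalents of nucleophile from its lowest to its highest value here does to the part of the solid electrophile that has reacted (what has only dissolved counts as not reacted) (changes below 5 percentage points count as none) (no change / it rises / it falls)

We climb the dawn flask from its fastest event, with nucleophile as charged. Acid set free is caught at once: at the start the balance holds 6400 protonated nucleophile per free acid. Target has a half-life of 0.33 min by over-reaction alone, shorter than the 0.72 min of electrophile by its first step alone, so target passes on to over-reaction product soon after it forms. Dissolving approaches the solubility with a half-time of 0.525 min, which lies between those two.

So each electrophile going the whole way costs 3.00 of nucleophile: one for the bond, one for the acid, one for target. Held against this nucleophile price, the charges of both recipes make nucleophile the limiting reagent.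

On the last rung, we take dissolved electrophile to stand where dissolving and reaction balance. The pace is then the solubility times the dissolution coefficient times the pseudo-first-order reaction coefficient, over the sum of the two coefficients. Nucleophile falls throughout, so we roughly take half its charge as the mean. That gives 0.986 mM/min at dawn and 1.19 mM/min at dusk. Over 10 min, our reckoning is 49.3% reacted at dawn and 59.3% at dusk, a rise of 10 percentage points.

The forecast stood a little above us, at 62% for dusk and 51% for dawn, and said it rises, holding that “the extra nucleophile at dusk keeps the rate higher”.

The part reacted at the end is 62.1% in the dusk flask and 50.3% in the dawn flask, so on raising the nucleophile it rises, by 12 points. At the end of the dusk flask, 30.2% of the charged nucleophile is still free. The price, applied to that dusk conversion, leaves 28.3%, slightly less.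

A neighbour of dawn charged with 8.00 equiv stands above the price, so if its solid is used up, the price leaves 62.5% of its nucleophile free. Computed, 63% stays free, the solid electrophile runs out first with 0.014% left, solid or dissolved, and over-reaction product reaches >99.9%.

The constants are assumed; the result is computed.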